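The route rests on cutting C3–C4 and C4–C5 of ring A (the ten-membered carbocycle C1–C10), so that the quaternary carbinol carbon C4, flanked by the methylenes C3 and C5 and the oxygenated carbons C2 and C6, becomes the carbon of a silyl dithiane. In one flask the lithiated dithiane opens an alkynyl epoxide at C5, a Brook shift moves silicon to O6, and the regenerated anion opens a vinyl epoxide at C3. The precursors are two enantiopure terminal epoxides and a 2-silyl-1,3-dithiane. The alkyne later becomes a maleic anhydride (C7, C8, C11, C12), and a Wittig closure of C8=C9 completes ring A and butenolide ring B.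

Key step: step 9

Numbering used in the text (target numbering): ring A = C1 (=CH next to C2), C2 (CH–OAc), C3 (CH2), C4 (C(CH3)OH), C5 (CH2), C6 (CH–O-methacryloyl), C7 and C8 (fusion carbons), C9 (=CH), C10 (C(CH3)=). Ring B = butenolide O–C8–C7=C11–C12(=O). C13 = the CH2OH carbon on C11. Locants inside systematic names are the IUPAC locants of that compound.

Remarks on the chemistry (assumptions):
- In the target the C4 hydroxyl is anti to both O2 and O6 along the C2–C6 chain. A chelate-controlled methyl addition to a C4 ketone places the new hydroxyl syn to the chelating oxygen. C2 is therefore carried through the coupling as its R epimer (from the (S)-vinyl epoxide, made from (R)-glyceraldehyde acetonide) and inverted when the acetate is introduced. C6 is carried unchanged.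
- O13 carries TBDPS rather than TBS, so that the secondary O6–TBS ether can be removed selectively before methacrylation.
- An allylmetal at C9 would react through C1. Ring A is therefore closed with a phosphorus ylide at C9, which reacts through C9 and forms C8=C9 directly.
- 2-(tert-Butyldimethylsilyl)-1,3-dithiane, the silyl propargyl ether 1 and (R)-glyceraldehyde acetonide are taken as purchased.

Step 1
Reactants: 1 tert-butyldiphenyl(prop-2-yn-1-yloxy)silane; 2 2-chloro-N-methoxy-N-methylacetamide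
Product: 3 5-[(tert-butyldiphenylsilyl)oxy]-1-chloropent-3-yn-2-one
Conditions: n-BuLi, THF, −78 °C; then 2, −78 → −20 °C; aq NH4Cl
Reagents that add atoms: none
Why: Weinreb ketone synthesis: the lithium acetylide adds once to the N-methoxy-N-methylamide and the chelated tetrahedral intermediate survives until work-up, so the chloromethyl ynone should form without over-addition.

Step 2
Reactants: 3 chloromethyl ynone
Product: 4 (2S)-5-[(tert-butyldiphenylsilyl)oxy]-1-chloropent-3-yn-2-ol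
Conditions: RuCl[(R,R)-TsDPEN](p-cymene) (2 mol%), HCO2H/Et3N (5:2), CH2Cl2, 0 °C → rt
Reagents that add atoms: none
Why: Noyori asymmetric transfer hydrogenation: the alkynyl group takes the π-recognition site of the catalyst, so the (R,R)-ligand should deliver hydride to the face that gives the (S)-chlorohydrin (S because CH2Cl outranks the alkyne); the sense is to be confirmed by Mosher ester analysis.

Step 3
Reactants: 4 (S)-chlorohydrin
Product: 5 tert-butyl({3-[(2S)-oxiran-2-yl]prop-2-yn-1-yl}oxy)diphenylsilane (alkynyl epoxide)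
Conditions: K2CO3, MeOH, 0 °C → rt
Reagents that add atoms: none
Why: Intramolecular Williamson closure: the alkoxide displaces the primary chloride, so the C–O bond at the stereocentre is not broken and its configuration (the later C6) is kept.

Step 4
Reactants: 6 (4R)-2,2-dimethyl-1,3-dioxolane-4-carbaldehyde; 7 ethyl 2-(triphenylphosphoranylidene)propanoate
Product: 8 ethyl (2E)-3-[(4S)-2,2-dimethyl-1,3-dioxolan-4-yl]-2-methylprop-2-enoate
Conditions: CH2Cl2, 0 °C → rt
Reagents that add atoms: none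
Why: Wittig olefination with a stabilised ylide should give the E trisubstituted enoate (the C1=C10 alkene); the stereocentre is untouched and changes descriptor from R to S only through priorities.

Step 5
Reactants: 8 enoate
Product: 9 (2E)-3-[(4S)-2,2-dimethyl-1,3-dioxolan-4-yl]-2-methylprop-2-en-1-ol
Conditions: i-Bu2AlH, CH2Cl2, −78 → 0 °C; aq potassium sodium tartrate
Reagents that add atoms: none
Why: 1,2-Reduction of a conjugated ester by the aluminium hydride gives the allylic alcohol (C9) without touching the alkene or the acetonide.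

Step 6
Reactants: 9 allylic alcohol
Product: 10 (4S)-4-{(1E)-3-[(4-methoxybenzyl)oxy]-2-methylprop-1-en-1-yl}-2,2-dimethyl-1,3-dioxolane
Conditions: NaH, 4-methoxybenzyl chloride, n-Bu4NI (cat.), THF/DMF, 0 °C → rt
Reagents that add atoms: 4-methoxybenzyl chloride, COc1ccc(CCl)cc1
Why: Williamson etherification of the primary alkoxide; the PMB group can later be removed oxidatively in the presence of silyl ethers and the acetate.

Step 7
Reactants: 10 PMB ether acetonide
Product: 11 (2S,3E)-5-[(4-methoxybenzyl)oxy]-4-methylpent-3-ene-1,2-diol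
Conditions: AcOH/H2O (4:1), rt → 40 °C
Reagents that add atoms: none
Why: Mild acid hydrolysis of the isopropylidene acetal frees the 1,2-diol while the PMB ether survives.

Step 8
Reactants: 11 diol
Product: 12 (2S)-2-{(1E)-3-[(4-methoxybenzyl)oxy]-2-methylprop-1-en-1-yl}oxirane (vinyl epoxide)
Conditions: NaH, 1-(2,4,6-triisopropylbenzenesulfonyl)imidazole, THF, 0 °C → rt
Reagents that add atoms: none
Why: One-pot diol-to-epoxide conversion: the hindered sulfonyl imidazole sulfonylates the primary alkoxide selectively and the secondary alkoxide displaces it, so the allylic stereocentre (the later C2) keeps its configuration.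

Step 9
Reactants: 13 2-(tert-butyldimethylsilyl)-1,3-dithiane; 5 alkynyl epoxide; 12 vinyl epoxide
Product: 17 2-{(2R)-2-[(tert-butyldimethylsilyl)oxy]-5-[(tert-butyldiphenylsilyl)oxy]pent-3-yn-1-yl}-2-{(2R,3E)-2-hydroxy-5-[(4-methoxybenzyl)oxy]-4-methylpent-3-en-1-yl}-1,3-dithiane (linchpin adduct), via lithiated silyl dithiane 14 (not isolated), via lithium alkoxide 15 (not isolated), via silyloxy lithio dithiane 16 (not isolated)
Conditions: t-BuLi, Et2O, −78 → −45 °C; 5, Et2O, −78 → −25 °C; then 12, HMPA/Et2O, −78 °C → rt; aq NH4Cl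
Reagents that add atoms: none
Why: This is an anion relay (linchpin) coupling of a 2-silyl-1,3-dithiane with two different epoxides, a known reaction type. Lithiated 13 (14) opens alkynyl epoxide 5 by SN2 attack at its CH2 terminus (C5) in ether, where alkoxide 15 keeps its C–Si bond; adding HMPA with epoxide 12 triggers the 1,4-Brook shift of silicon from C4 to O6, and the regenerated carbanion 16 opens vinyl epoxide 12 at its CH2 terminus (C3). No ring is closed and no stereocentre is created: C6 and C2 come unchanged from the two epoxides because only the unsubstituted epoxide carbons are attacked. The step needs terminal SN2 opening and not SN2′ addition: the copper-free organolithium secures this for the alkynyl epoxide, and the distal alkene carbon C10 of 12 is fully substituted (CH3, CH2OPMB), so SN2′ attack would have to build a quaternary centre. It also needs the Brook shift to wait for the second epoxide, which the ether solvent and low temperature should secure. O6 emerges silylated and O2 free, the differentiation used in step 11.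

Step 10
Reactants: 17 linchpin adduct
Product: 18 (2E,4R,8R)-8-[(tert-butyldimethylsilyl)oxy]-11-[(tert-butyldiphenylsilyl)oxy]-4-hydroxy-1-[(4-methoxybenzyl)oxy]-2-methylundec-2-en-9-yn-6-one
Conditions: MeI, CaCO3, MeCN/H2O (9:1), 45 °C
Reagents that add atoms: water, O
Why: Alkylative dithiane hydrolysis: S-methylation makes the thioacetal a leaving group and water gives the C4 ketone under buffered conditions that should spare the silyl ethers, the PMB ether and the alkyne.

Step 11
Reactants: 18 β-hydroxy ketone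
Product: 19 (2E,4R,6S,8R)-8-[(tert-butyldimethylsilyl)oxy]-11-[(tert-butyldiphenylsilyl)oxy]-1-[(4-methoxybenzyl)oxy]-2,6-dimethylundec-2-en-9-yne-4,6-diol
Conditions: MeMgBr (4 equiv, Et2O solution), CH2Cl2, −78 → −40 °C; aq NH4Cl
Reagents that add atoms: methylmagnesium bromide, C[Mg]Br
Why: Cram-chelate 1,3-induction: the first equivalent forms the C2 magnesium alkoxide, which ties the C4 carbonyl into a six-membered chelate with the C1 alkenyl group equatorial, so methyl should add to the ring face anti to that group and place the C4 hydroxyl syn to O2, while the silylated O6 stays out of the chelate.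

Step 12
Reactants: 19 syn-1,3-diol
Product: 20 (2E,4S,6S,8R)-8-[(tert-butyldimethylsilyl)oxy]-11-[(tert-butyldiphenylsilyl)oxy]-6-hydroxy-1-[(4-methoxybenzyl)oxy]-2,6-dimethylundec-2-en-9-yn-4-yl acetate
Conditions: PPh3, DIAD, AcOH, toluene, 0 °C → rt
Reagents that add atoms: acetic acid, CC(=O)O
Why: Mitsunobu esterification: the secondary allylic C2 alcohol is activated as its alkoxyphosphonium ion and displaced by acetate with inversion (R to S), which sets the anti relation between O2 and the C4 hydroxyl and installs the acetate at once; the tertiary alcohol does not react.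

Step 13
Reactants: 20 hydroxy acetate
Product: 21 (2E,4S,6S,8R)-8-[(tert-butyldimethylsilyl)oxy]-11-[(tert-butyldiphenylsilyl)oxy]-1-[(4-methoxybenzyl)oxy]-2,6-dimethyl-6-[(triethylsilyl)oxy]undec-2-en-9-yn-4-yl acetate
Conditions: TESOTf, 2,6-lutidine, CH2Cl2, −78 → 0 °C
Reagents that add atoms: triethylsilyl trifluoromethanesulfonate, CC[Si](CC)(CC)OS(=O)(=O)C(F)(F)F
Why: Silyl triflate silylation of the tertiary C4 alcohol, which would otherwise open the anhydride of step 14 at C8 to a six-membered lactone.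

Step 14
Reactants: 21 alkyne
Product: 22 (2E,4S,6S,8R)-8-[(tert-butyldimethylsilyl)oxy]-8-(4-{[(tert-butyldiphenylsilyl)oxy]methyl}-2,5-dioxo-2,5-dihydrofuran-3-yl)-1-[(4-methoxybenzyl)oxy]-2,6-dimethyl-6-[(triethylsilyl)oxy]oct-2-en-4-yl acetate
Conditions: PdI2 (5 mol%), KI, CO/air (4:1, 20 atm), dioxane/H2O, 60 °C
Reagents that add atoms: carbon monoxide, [C-]#[O+]; water, O
Why: Oxidative dicarbonylation of an alkyne to a maleic anhydride: syn addition of a Pd–CO2H unit across C7≡C11, CO insertion and hydrolysis give the cis diacid (new carbons C8 and C12), which as a dialkylmaleic acid should close to the anhydride spontaneously while air reoxidises palladium.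

Step 15
Reactants: 22 anhydride PMB ether
Product: 23 (2E,4S,6S,8R)-8-[(tert-butyldimethylsilyl)oxy]-8-(4-{[(tert-butyldiphenylsilyl)oxy]methyl}-2,5-dioxo-2,5-dihydrofuran-3-yl)-1-hydroxy-2,6-dimethyl-6-[(triethylsilyl)oxy]oct-2-en-4-yl acetate
Conditions: DDQ, CH2Cl2/pH 7 phosphate buffer, 0 °C
Reagents that add atoms: none
Why: Oxidative cleavage of the PMB ether by hydride abstraction and hydrolysis frees the C9 alcohol; a dialkylmaleic anhydride re-closes in water and should survive the buffer.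

Step 16
Reactants: 23 allylic alcohol
Product: 25 [(2E,4S,6S,8R)-4-(acetyloxy)-8-[(tert-butyldimethylsilyl)oxy]-8-(4-{[(tert-butyldiphenylsilyl)oxy]methyl}-2,5-dioxo-2,5-dihydrofuran-3-yl)-2,6-dimethyl-6-[(triethylsilyl)oxy]oct-2-en-1-yl]triphenylphosphonium bromide, via allylic bromide 24 (not isolated)
Conditions: CBr4, PPh3 (3 equiv), 2,6-lutidine, MeCN, 0 → 40 °C
Reagents that add atoms: triphenylphosphine, c1ccc(cc1)P(c1ccccc1)c1ccccc1; carbon tetrabromide, BrC(Br)(Br)Br
Why: Appel bromination of the primary allylic alcohol followed by SN2 quaternisation of the bromide with the excess phosphine under neutral conditions; the tetrasubstituted anhydride is a poor acceptor for the phosphine.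

Step 17
Reactants: 25 phosphonium bromide
Product: 27 (4R,6S,8S,9E,11E)-4-[(tert-butyldimethylsilyl)oxy]-3-{[(tert-butyldiphenylsilyl)oxy]methyl}-6,10-dimethyl-2-oxo-6-[(triethylsilyl)oxy]-2,4,5,6,7,8-hexahydrocyclodeca[b]furan-8-yl acetate, via phosphorus ylide 26 (not isolated)
Conditions: slow addition of 25 to KN(SiMe3)2 (1.0 equiv), THF (0.002 M), −78 °C → rt
Reagents that add atoms: none
Why: Proposed new method: the allylic ylide at C9 should add to anhydride carbonyl C8, the only carbonyl whose attack gives an ortho-fused ten-membered ring (attack at C12 would need a bridged eleven-membered ring and is screened by the CH2OTBDPS group), and loss of Ph3PO then gives the C8=C9 enol lactone with the ring-enforced geometry (C7 and C10 cis); the closest known reaction types are the Wittig olefination of cyclic anhydrides to ylidene lactones and Wittig macrocyclisation onto aldehydes.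

Step 18
Reactants: 27 macrocycle
Product: 28 (4R,6R,8S,9E,11E)-3-{[(tert-butyldiphenylsilyl)oxy]methyl}-4,6-dihydroxy-6,10-dimethyl-2-oxo-2,4,5,6,7,8-hexahydrocyclodeca[b]furan-8-yl acetate
Conditions: 48% aq HF, MeCN, 0 °C
Reagents that add atoms: none
Why: Acidic desilylation cleaves the TES and the secondary TBS ether much faster than the primary TBDPS ether, freeing O6 and O4 while O13 stays protected (the descriptor at the carbinol carbon changes to R only through priorities).

Step 19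
Reactants: 28 diol
Product: 29 (4R,6S,8S,9E,11E)-8-(acetyloxy)-3-{[(tert-butyldiphenylsilyl)oxy]methyl}-6-hydroxy-6,10-dimethyl-2-oxo-2,4,5,6,7,8-hexahydrocyclodeca[b]furan-4-yl 2-methylprop-2-enoate
Conditions: methacrylic anhydride, Et3N, DMAP (cat.), CH2Cl2, 0 °C → rt
Reagents that add atoms: methacrylic anhydride, C=C(C)C(=O)OC(=O)C(C)=C
Why: DMAP-catalysed acylation reaches only the secondary C6 hydroxyl, the tertiary C4 hydroxyl being too hindered under these conditions, and C6 keeps its configuration.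

Step 20
Reactants: 29 silyl ether
Product: 30 (4R,6S,8S,9E,11E)-8-(acetyloxy)-6-hydroxy-3-(hydroxymethyl)-6,10-dimethyl-2-oxo-2,4,5,6,7,8-hexahydrocyclodeca[b]furan-4-yl 2-methylprop-2-enoate (target)
Conditions: HF·pyridine, pyridine, THF, 0 °C → rt
Reagents that add atoms: none
Why: Buffered fluoride desilylation removes the primary TBDPS group and should leave the two esters, the enol lactone and the tertiary alcohol untouched.

Compound list
1 | tert-butyldiphenyl(prop-2-yn-1-yloxy)silane | C#CCO[Si](c1ccccc1)(c1ccccc1)C(C)(C)C | starting material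
2 | 2-chloro-N-methoxy-N-methylacetamide | CON(C)C(=O)CCl | starting material
3 | 5-[(tert-butyldiphenylsilyl)oxy]-1-chloropent-3-yn-2-one | ClCC(=O)C#CCO[Si](c1ccccc1)(c1ccccc1)C(C)(C)C | intermediate
4 | (2S)-5-[(tert-butyldiphenylsilyl)oxy]-1-chloropent-3-yn-2-ol | ClC[C@@H](O)C#CCO[Si](c1ccccc1)(c1ccccc1)C(C)(C)C | intermediate
5 | tert-butyl({3-[(2S)-oxiran-2-yl]prop-2-yn-1-yl}oxy)diphenylsilane (alkynyl epoxide) | O1C[C@@H]1C#CCO[Si](c1ccccc1)(c1ccccc1)C(C)(C)C | intermediate
6 | (4R)-2,2-dimethyl-1,3-dioxolane-4-carbaldehyde | CC1(C)OC[C@H](C=O)O1 | starting material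
7 | ethyl 2-(triphenylphosphoranylidene)propanoate | CCOC(=O)C(C)=P(c1ccccc1)(c1ccccc1)c1ccccc1 | starting material
8 | ethyl (2E)-3-[(4S)-2,2-dimethyl-1,3-dioxolan-4-yl]-2-methylprop-2-enoate | CC1(C)OC[C@H](/C=C(C)/C(=O)OCC)O1 | intermediate
9 | (2E)-3-[(4S)-2,2-dimethyl-1,3-dioxolan-4-yl]-2-methylprop-2-en-1-ol | CC1(C)OC[C@H](/C=C(C)/CO)O1 | intermediate
10 | (4S)-4-{(1E)-3-[(4-methoxybenzyl)oxy]-2-methylprop-1-en-1-yl}-2,2-dimethyl-1,3-dioxolane | CC1(C)OC[C@H](/C=C(C)/COCc2ccc(OC)cc2)O1 | intermediate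
11 | (2S,3E)-5-[(4-methoxybenzyl)oxy]-4-methylpent-3-ene-1,2-diol | OC[C@@H](O)/C=C(C)/COCc1ccc(OC)cc1 | intermediate
12 | (2S)-2-{(1E)-3-[(4-methoxybenzyl)oxy]-2-methylprop-1-en-1-yl}oxirane (vinyl epoxide) | C1O[C@H]1/C=C(C)/COCc1ccc(OC)cc1 | intermediate
13 | 2-(tert-butyldimethylsilyl)-1,3-dithiane | CC(C)(C)[Si](C)(C)C1SCCCS1 | starting material
14 | 2-(tert-butyldimethylsilyl)-2-lithio-1,3-dithiane | [Li]C1([Si](C)(C)C(C)(C)C)SCCCS1 | intermediate
15 | lithium (2R)-1-[2-(tert-butyldimethylsilyl)-1,3-dithian-2-yl]-5-[(tert-butyldiphenylsilyl)oxy]pent-3-yn-2-olate | [Li]O[C@@H](C#CCO[Si](c1ccccc1)(c1ccccc1)C(C)(C)C)CC1([Si](C)(C)C(C)(C)C)SCCCS1 | intermediate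
16 | 2-{(2R)-2-[(tert-butyldimethylsilyl)oxy]-5-[(tert-butyldiphenylsilyl)oxy]pent-3-yn-1-yl}-2-lithio-1,3-dithiane | CC(C)(C)[Si](C)(C)O[C@@H](C#CCO[Si](c1ccccc1)(c1ccccc1)C(C)(C)C)CC1([Li])SCCCS1 | intermediate
17 | 2-{(2R)-2-[(tert-butyldimethylsilyl)oxy]-5-[(tert-butyldiphenylsilyl)oxy]pent-3-yn-1-yl}-2-{(2R,3E)-2-hydroxy-5-[(4-methoxybenzyl)oxy]-4-methylpent-3-en-1-yl}-1,3-dithiane (linchpin adduct) | CC(C)(C)[Si](C)(C)O[C@@H](C#CCO[Si](c1ccccc1)(c1ccccc1)C(C)(C)C)CC1(SCCCS1)C[C@@H](O)/C=C(C)/COCc1ccc(OC)cc1 | intermediate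
18 | (2E,4R,8R)-8-[(tert-butyldimethylsilyl)oxy]-11-[(tert-butyldiphenylsilyl)oxy]-4-hydroxy-1-[(4-methoxybenzyl)oxy]-2-methylundec-2-en-9-yn-6-one | CC(C)(C)[Si](C)(C)O[C@@H](C#CCO[Si](c1ccccc1)(c1ccccc1)C(C)(C)C)CC(=O)C[C@@H](O)/C=C(C)/COCc1ccc(OC)cc1 | intermediate
19 | (2E,4R,6S,8R)-8-[(tert-butyldimethylsilyl)oxy]-11-[(tert-butyldiphenylsilyl)oxy]-1-[(4-methoxybenzyl)oxy]-2,6-dimethylundec-2-en-9-yne-4,6-diol | CC(C)(C)[Si](C)(C)O[C@@H](C#CCO[Si](c1ccccc1)(c1ccccc1)C(C)(C)C)C[C@@](C)(O)C[C@@H](O)/C=C(C)/COCc1ccc(OC)cc1 | intermediate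
20 | (2E,4S,6S,8R)-8-[(tert-butyldimethylsilyl)oxy]-11-[(tert-butyldiphenylsilyl)oxy]-6-hydroxy-1-[(4-methoxybenzyl)oxy]-2,6-dimethylundec-2-en-9-yn-4-yl acetate | CC(C)(C)[Si](C)(C)O[C@@H](C#CCO[Si](c1ccccc1)(c1ccccc1)C(C)(C)C)C[C@@](C)(O)C[C@H](OC(C)=O)/C=C(C)/COCc1ccc(OC)cc1 | intermediate
21 | (2E,4S,6S,8R)-8-[(tert-butyldimethylsilyl)oxy]-11-[(tert-butyldiphenylsilyl)oxy]-1-[(4-methoxybenzyl)oxy]-2,6-dimethyl-6-[(triethylsilyl)oxy]undec-2-en-9-yn-4-yl acetate | CC(C)(C)[Si](C)(C)O[C@@H](C#CCO[Si](c1ccccc1)(c1ccccc1)C(C)(C)C)C[C@@](C)(O[Si](CC)(CC)CC)C[C@H](OC(C)=O)/C=C(C)/COCc1ccc(OC)cc1 | intermediate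
22 | (2E,4S,6S,8R)-8-[(tert-butyldimethylsilyl)oxy]-8-(4-{[(tert-butyldiphenylsilyl)oxy]methyl}-2,5-dioxo-2,5-dihydrofuran-3-yl)-1-[(4-methoxybenzyl)oxy]-2,6-dimethyl-6-[(triethylsilyl)oxy]oct-2-en-4-yl acetate | CC(C)(C)[Si](C)(C)O[C@@H](C1=C(CO[Si](c2ccccc2)(c2ccccc2)C(C)(C)C)C(=O)OC1=O)C[C@@](C)(O[Si](CC)(CC)CC)C[C@H](OC(C)=O)/C=C(C)/COCc1ccc(OC)cc1 | intermediate
23 | (2E,4S,6S,8R)-8-[(tert-butyldimethylsilyl)oxy]-8-(4-{[(tert-butyldiphenylsilyl)oxy]methyl}-2,5-dioxo-2,5-dihydrofuran-3-yl)-1-hydroxy-2,6-dimethyl-6-[(triethylsilyl)oxy]oct-2-en-4-yl acetate | CC(C)(C)[Si](C)(C)O[C@@H](C1=C(CO[Si](c2ccccc2)(c2ccccc2)C(C)(C)C)C(=O)OC1=O)C[C@@](C)(O[Si](CC)(CC)CC)C[C@H](OC(C)=O)/C=C(C)/CO | intermediate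
24 | (2E,4S,6S,8R)-1-bromo-8-[(tert-butyldimethylsilyl)oxy]-8-(4-{[(tert-butyldiphenylsilyl)oxy]methyl}-2,5-dioxo-2,5-dihydrofuran-3-yl)-2,6-dimethyl-6-[(triethylsilyl)oxy]oct-2-en-4-yl acetate | CC(C)(C)[Si](C)(C)O[C@@H](C1=C(CO[Si](c2ccccc2)(c2ccccc2)C(C)(C)C)C(=O)OC1=O)C[C@@](C)(O[Si](CC)(CC)CC)C[C@H](OC(C)=O)/C=C(C)/CBr | intermediate
25 | [(2E,4S,6S,8R)-4-(acetyloxy)-8-[(tert-butyldimethylsilyl)oxy]-8-(4-{[(tert-butyldiphenylsilyl)oxy]methyl}-2,5-dioxo-2,5-dihydrofuran-3-yl)-2,6-dimethyl-6-[(triethylsilyl)oxy]oct-2-en-1-yl]triphenylphosphonium bromide | CC(C)(C)[Si](C)(C)O[C@@H](C1=C(CO[Si](c2ccccc2)(c2ccccc2)C(C)(C)C)C(=O)OC1=O)C[C@@](C)(O[Si](CC)(CC)CC)C[C@H](OC(C)=O)/C=C(C)/C[P+](c1ccccc1)(c1ccccc1)c1ccccc1.[Br-] | intermediate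
26 | (2E,4S,6S,8R)-8-[(tert-butyldimethylsilyl)oxy]-8-(4-{[(tert-butyldiphenylsilyl)oxy]methyl}-2,5-dioxo-2,5-dihydrofuran-3-yl)-2,6-dimethyl-6-[(triethylsilyl)oxy]-1-(triphenylphosphoranylidene)oct-2-en-4-yl acetate (ylide) | CC(C)(C)[Si](C)(C)O[C@@H](C1=C(CO[Si](c2ccccc2)(c2ccccc2)C(C)(C)C)C(=O)OC1=O)C[C@@](C)(O[Si](CC)(CC)CC)C[C@H](OC(C)=O)/C=C(C)/C=P(c1ccccc1)(c1ccccc1)c1ccccc1 | intermediate
27 | (4R,6S,8S,9E,11E)-4-[(tert-butyldimethylsilyl)oxy]-3-{[(tert-butyldiphenylsilyl)oxy]methyl}-6,10-dimethyl-2-oxo-6-[(triethylsilyl)oxy]-2,4,5,6,7,8-hexahydrocyclodeca[b]furan-8-yl acetate | CC(C)(C)[Si](C)(C)O[C@@H]1C[C@@](C)(O[Si](CC)(CC)CC)C[C@H](OC(C)=O)/C=C(C)/C=C2/OC(=O)C(CO[Si](c3ccccc3)(c3ccccc3)C(C)(C)C)=C21 | intermediate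
28 | (4R,6R,8S,9E,11E)-3-{[(tert-butyldiphenylsilyl)oxy]methyl}-4,6-dihydroxy-6,10-dimethyl-2-oxo-2,4,5,6,7,8-hexahydrocyclodeca[b]furan-8-yl acetate | O[C@@H]1C[C@@](C)(O)C[C@H](OC(C)=O)/C=C(C)/C=C2/OC(=O)C(CO[Si](c3ccccc3)(c3ccccc3)C(C)(C)C)=C21 | intermediate
29 | (4R,6S,8S,9E,11E)-8-(acetyloxy)-3-{[(tert-butyldiphenylsilyl)oxy]methyl}-6-hydroxy-6,10-dimethyl-2-oxo-2,4,5,6,7,8-hexahydrocyclodeca[b]furan-4-yl 2-methylprop-2-enoate | C=C(C)C(=O)O[C@@H]1C[C@@](C)(O)C[C@H](OC(C)=O)/C=C(C)/C=C2/OC(=O)C(CO[Si](c3ccccc3)(c3ccccc3)C(C)(C)C)=C21 | intermediate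
30 | (4R,6S,8S,9E,11E)-8-(acetyloxy)-6-hydroxy-3-(hydroxymethyl)-6,10-dimethyl-2-oxo-2,4,5,6,7,8-hexahydrocyclodeca[b]furan-4-yl 2-methylprop-2-enoate | C=C(C)C(=O)O[C@@H]1C[C@@](C)(O)C[C@H](OC(C)=O)/C=C(C)/C=C2/OC(=O)C(CO)=C21 | target

Total step count: 20 steps.
Longest linear sequence: 17 steps (steps 4–20, from aldehyde 6); the alkynyl epoxide branch (steps 1–3) joins at step 9.

Steps most likely to fail

1. Step 17 (the proposed new method). The base may remove a proton next to the anhydride (at C13 or C6) instead of forming the ylide. The ylide may lose acetate by vinylogous elimination. The anhydride may be opened by C-acylation without loss of phosphine oxide, or react between molecules. Fallback, setting out from alcohol 23 and returning at macrocycle 27, separates carbon–carbon bond formation from olefination with known reaction types. The bromide 24 is made as in step 16 without phosphine excess and displaced with PhSO2Na in DMF to give the allylic sulfone (2E,4S,6S,8R)-8-[(tert-butyldimethylsilyl)oxy]-8-(4-{[(tert-butyldiphenylsilyl)oxy]methyl}-2,5-dioxo-2,5-dihydrofuran-3-yl)-2,6-dimethyl-1-(phenylsulfonyl)-6-[(triethylsilyl)oxy]oct-2-en-4-yl acetate F1. Its α-sulfonyl carbanion (LiN(SiMe3)2, THF, high dilution, −78 °C) is acylated at C8 by the anhydride, giving the ring-closed keto sulfone in its lactol form, the C8-hydroxy C9-phenylsulfonyl butenolide F2 (mixture at C8 and C9). Reductive desulfonylation of the β-keto sulfone with SmI2 gives the C8 hydroxybutenolide F3. Dehydration toward C9 (MsCl, Et3N) gives 27.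

2. Step 14. Carbopalladation of the hindered internal alkyne may be slow. The TES ether may be lost, after which the C4 hydroxyl would lactonise onto the anhydride. The allylic acetate may be ionised by transient zerovalent palladium. Fallback, setting out from alkyne 21 and returning at anhydride 22, builds the two carbonyl carbons one at a time. The titanium alkoxide–alkyne complex (Ti(OiPr)4, i-PrMgCl, Et2O, −78 → −50 °C) is carboxylated with CO2 and the remaining vinyl–titanium bond is cleaved with I2. This should give the (Z)-β-iodoacrylic acid (2Z,4R,6S,8S,9E)-8-(acetyloxy)-4-[(tert-butyldimethylsilyl)oxy]-2-{[(tert-butyldiphenylsilyl)oxy]methyl}-3-iodo-11-[(4-methoxybenzyl)oxy]-6,10-dimethyl-6-[(triethylsilyl)oxy]undeca-2,9-dienoic acid F4; the other regioisomer would converge on the same anhydride. Carbonylative ring closure (PdCl2(PPh3)2 cat., CO 1 atm, Et3N, THF) then gives 22.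

3. Step 12. The activated allylic alcohol may ionise to an allyl cation stabilised by the trisubstituted alkene, which would erode the configuration at C2 or transpose the acetate; the neighbouring tertiary hydroxyl may also interfere. Fallback, setting out from diol 19 and returning at acetate 20, replaces substitution by oxidation and directed reduction. MnO2 in CH2Cl2 oxidises the allylic alcohol to the enone (2E,6R,8R)-8-[(tert-butyldimethylsilyl)oxy]-11-[(tert-butyldiphenylsilyl)oxy]-6-hydroxy-1-[(4-methoxybenzyl)oxy]-2,6-dimethylundec-2-en-9-yn-4-one F5. Evans–Saksena reduction (Me4NBH(OAc)3, MeCN/AcOH, −30 °C) delivers hydride internally from boron bound to the C4 hydroxyl and should give the 1,3-anti diol (2E,4S,6S,8R)-8-[(tert-butyldimethylsilyl)oxy]-11-[(tert-butyldiphenylsilyl)oxy]-1-[(4-methoxybenzyl)oxy]-2,6-dimethylundec-2-en-9-yne-4,6-diol F6. Acetylation of the secondary hydroxyl (Ac2O, pyridine) gives 20.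

Further compounds
F1 | step 17 | (2E,4S,6S,8R)-8-[(tert-butyldimethylsilyl)oxy]-8-(4-{[(tert-butyldiphenylsilyl)oxy]methyl}-2,5-dioxo-2,5-dihydrofuran-3-yl)-2,6-dimethyl-1-(phenylsulfonyl)-6-[(triethylsilyl)oxy]oct-2-en-4-yl acetate | CC(C)(C)[Si](C)(C)O[C@@H](C1=C(CO[Si](c2ccccc2)(c2ccccc2)C(C)(C)C)C(=O)OC1=O)C[C@@](C)(O[Si](CC)(CC)CC)C[C@H](OC(C)=O)/C=C(C)/CS(=O)(=O)c1ccccc1
F2 | step 17 | C8-hydroxy C9-phenylsulfonyl butenolide (lactol form of the ring-closed keto sulfone, mixture at C8 and C9) | CC(C)(C)[Si](C)(C)O[C@@H]1C[C@@](C)(O[Si](CC)(CC)CC)C[C@H](OC(C)=O)/C=C(C)/C(S(=O)(=O)c3ccccc3)C2(O)OC(=O)C(CO[Si](c3ccccc3)(c3ccccc3)C(C)(C)C)=C21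
F3 | step 17 | C8 hydroxybutenolide (lactol form of the ring-closed keto acid, mixture at C8) | CC(C)(C)[Si](C)(C)O[C@@H]1C[C@@](C)(O[Si](CC)(CC)CC)C[C@H](OC(C)=O)/C=C(C)/CC2(O)OC(=O)C(CO[Si](c3ccccc3)(c3ccccc3)C(C)(C)C)=C21
F4 | step 14 | (2Z,4R,6S,8S,9E)-8-(acetyloxy)-4-[(tert-butyldimethylsilyl)oxy]-2-{[(tert-butyldiphenylsilyl)oxy]methyl}-3-iodo-11-[(4-methoxybenzyl)oxy]-6,10-dimethyl-6-[(triethylsilyl)oxy]undeca-2,9-dienoic acid | CC(C)(C)[Si](C)(C)O[C@@H](/C(I)=C(\CO[Si](c1ccccc1)(c1ccccc1)C(C)(C)C)C(=O)O)C[C@@](C)(O[Si](CC)(CC)CC)C[C@H](OC(C)=O)/C=C(C)/COCc1ccc(OC)cc1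
F5 | step 12 | (2E,6R,8R)-8-[(tert-butyldimethylsilyl)oxy]-11-[(tert-butyldiphenylsilyl)oxy]-6-hydroxy-1-[(4-methoxybenzyl)oxy]-2,6-dimethylundec-2-en-9-yn-4-one | CC(C)(C)[Si](C)(C)O[C@@H](C#CCO[Si](c1ccccc1)(c1ccccc1)C(C)(C)C)C[C@@](C)(O)CC(=O)/C=C(C)/COCc1ccc(OC)cc1
F6 | step 12 | (2E,4S,6S,8R)-8-[(tert-butyldimethylsilyl)oxy]-11-[(tert-butyldiphenylsilyl)oxy]-1-[(4-methoxybenzyl)oxy]-2,6-dimethylundec-2-en-9-yne-4,6-diol | CC(C)(C)[Si](C)(C)O[C@@H](C#CCO[Si](c1ccccc1)(c1ccccc1)C(C)(C)C)C[C@@](C)(O)C[C@H](O)/C=C(C)/COCc1ccc(OC)cc1
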